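**Remark on the chemistry:** the target, 2-(2,4-dihydroxyphenyl)-5-hydroxy-7-methoxy-3-(3-methylbut-2-en-1-yl)-4H-chromen-4-one, has no stereocentre, no stereogenic double bond and no configurationally stable axis. "Single enantiomer" is therefore taken to mean the single constitutional isomer drawn.

## The problem

The target is a flavone: rings A and C are fused as a 4H-chromen-4-one and ring B is a 2,4-dihydroxyphenyl group on C2. It carries 5-OH, 7-OMe and a prenyl group on C3, and nothing has to be controlled in space. What has to be controlled is position. The C2=C3 double bond of the pyranone is fully substituted, with the ortho-oxygenated aryl on the oxygen-bearing carbon C2 and an sp3 CH2 on the carbonyl-bearing carbon C3, and C3 of a finished flavone cannot be prenylated directly in a practical way. The four phenolic oxygens must end up differentiated: O7 methylated, and O5 (chelated to the C4 carbonyl), O2′ and O4′ free. The prenyl alkene lies within reach of the 2′-hydroxyl and will not tolerate strong protic or Lewis acids, electrophilic halogen, quinone oxidants or hydrogenolysis, and the resorcinol B ring is easily halogenated; this limits both the ring-forming chemistry and the protecting groups. The feature on which the plan rests is the atom sequence O1–C2(aryl)=C3(CH2R)–C4(=O) of ring C: C2 and C3 are at the oxidation level of an unsymmetrical aryl/alkyl alkyne, and C4 with O1 on the neighbouring ring-A carbons C4a and C8a is a salicylaldehyde that has lost its formyl and hydroxyl hydrogens. Ring A adds a second advantage: C4a is flanked by two oxygen-bearing carbons (C5 and C8a) that are equivalent by symmetry in a 2,6-dihydroxy-4-methoxyphenyl precursor, so closure through either oxygen gives the same chromone and the other hydroxyl becomes the 5-OH without protection.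

## Retrosynthesis

**Target 9 to protected flavone 8.** The O2′–CH2 and O4′–CH2 bonds of two methoxymethyl (MOM) ethers are cut. Ring B has to enter as an aryl alkyne, and a free hydroxyl ortho to an alkyne would add to it (benzofuran formation) under almost any metal catalyst, so O2′ must be masked until ring C exists; O4′ is masked with it. An acetal is chosen because the route meets only carbonate bases, copper(I) and hot acetate before the last step, and because it leaves under dilute methanolic acid. The 5-OH stays free throughout.

**Flavone 8 to aldehyde 2 and alkyne 7 (key disconnection).** The O1–C2 and C3–C4 bonds of ring C are cut together, which returns 2,6-dihydroxy-4-methoxybenzaldehyde 2 and the aryl prenylmethyl alkyne 7. The neighbouring cuts (O1–C2 with C3–C1″ through a 1,3-diketone, or C3–C1″ alone on a finished flavone) all require a separate operation at C3. Here the prenyl group is already part of one building block and the whole tetrasubstituted C2=C3 unit arrives intact. The precursors have 8 and 17 carbons and neither contains ring C. The forward reaction must insert the alkyne into the formyl C–H and phenolic O–H of 2 with the aryl-bearing carbon going to oxygen, and must leave the prenyl alkene, the MOM acetals and the spectator hydroxyl untouched.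

**Alkyne 7 to terminal alkyne 5 and prenyl bromide 6.** The bond between the alkyne carbon and the prenyl CH2 is cut. The forward reaction is a copper-catalysed alkynyl–allyl coupling, which must occur at the primary carbon of 6. The alternative cut at the aryl–alkyne bond is kept as a fallback.

**Terminal alkyne 5 to aldehyde 4 to 2,4-dihydroxybenzaldehyde 3.** The triple bond is traced back to the formyl group of 4 by a one-carbon homologation, and 4 to commercial 3 by cutting the two O–CH2 acetal bonds.

**Aldehyde 2 to 2,4,6-trihydroxybenzaldehyde 1.** The O–CH3 bond is cut. The forward reaction must methylate only the hydroxyl para to the formyl group; the two ortho hydroxyls need not be told apart, because they are equivalent.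

## Roads not taken

**Alternative 1:** the most obvious plan cuts O1–C2 (cyclodehydration) and C3–C1″ (alkylation). The forward key step is C-prenylation of a Baker–Venkataraman 1,3-diketone with 6 to give the 2-prenyl-1,3-diketone A1, followed by acid closure of ring C. The chosen plan is better for three reasons. The diketone enolate is ambident (O- versus C-alkylation, dialkylation). Closing a 2-substituted diketone to the tetrasubstituted C2=C3 bond needs acid strong enough to unmask the 2′-OH and threaten the prenyl alkene next to it. The sequence is linear, building ring C on one chain by acylation, acyl transfer, alkylation and dehydration, whereas the annulation makes both ring bonds and sets both substituents at once from two fragments under non-acidic conditions.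

**Alternative 2:** cut C3–C1″ on a finished flavone. Ring C would be built without the C3 substituent, C3 iodinated, and the 3-iodoflavone A2 cross-coupled with a prenyl stannane or boronate. The chosen plan is better because electrophilic iodine would have to select C3 over the far more nucleophilic positions C6/C8 and C3′/C5′ of the two oxygenated rings. Prenyl–metal partners also tend to give mixtures of linear and 1,1-dimethylallyl products through allyl transposition at palladium. Finally, three operations (ring formation, halogenation, coupling) do what the annulation does in one.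

**Alternative 3:** cut C3–C1″ as an intramolecular relay from O2′. The 2′-O-prenyl ether A3 would undergo an aromatic Claisen shift to the substituted ortho carbon C1′, then a Cope shift from C1′ to C3, and tautomerise; two [3,3] shifts would return the linear prenyl group. The idea is atom-economic and uses the 2′-OH. However, the open ortho carbon C3′ competes, and migration there is made irreversible by tautomerisation to the 3′-(1,1-dimethylallyl) isomer A4; the Cope shift from C1′ can also run to C5′. Nothing in A3 enforces the required selectivity, whereas the chosen key step has an electronic and a chelation bias in the substrate.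

Key step: step 5

## Route

Step 1
Reactants: 1 2,4,6-trihydroxybenzaldehyde
Product: 2 2,6-dihydroxy-4-methoxybenzaldehyde
Conditions: MeI (1.0 equiv), K2CO3 (1.0 equiv), DMF, 0 °C to rt
Reagents that add atoms: iodomethane, CI
Why: Selective Williamson O-methylation; the 4-OH is para to the formyl group, the most acidic and least hindered of the three and never engaged in the hydrogen bond to the carbonyl oxygen, so one equivalent of base and electrophile should alkylate it first, and the two remaining hydroxyls are equivalent.

Step 2
Reactants: 3 2,4-dihydroxybenzaldehyde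
Product: 4 2,4-bis(methoxymethoxy)benzaldehyde
Conditions: MOMCl (2.6 equiv), K2CO3, acetone, reflux
Reagents that add atoms: chloromethyl methyl ether, COCCl
Why: Williamson-type O-alkylation of both phenols to MOM acetals; excess reagent and heating should also convert the chelated 2-OH.

Step 3
Reactants: 4 2,4-bis(methoxymethoxy)benzaldehyde
Product: 5 1-ethynyl-2,4-bis(methoxymethoxy)benzene
Conditions: dimethyl (1-diazo-2-oxopropyl)phosphonate, K2CO3, MeOH, rt
Reagents that add atoms: dimethyl (1-diazo-2-oxopropyl)phosphonate, COP(=O)(OC)C(=[N+]=[N-])C(C)=O
Why: Seyferth–Gilbert homologation in the Ohira–Bestmann variant; the diazophosphonate anion released by methanolysis olefinates the aldehyde, and loss of nitrogen with 1,2-hydrogen shift should give the terminal alkyne, while the carbonate/methanol medium leaves the MOM acetals intact.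

Step 4
Reactants: 5 1-ethynyl-2,4-bis(methoxymethoxy)benzene; 6 1-bromo-3-methylbut-2-ene (prenyl bromide)
Product: 7 2,4-bis(methoxymethoxy)-1-(5-methylhex-4-en-1-yn-1-yl)benzene
Conditions: CuI (10 mol %), K2CO3, DMF, rt, N2
Reagents that add atoms: none
Why: Copper-catalysed coupling of a terminal alkyne with an allylic halide through the copper(I) acetylide; substitution at the primary carbon of 6 is favoured over attack at the tertiary terminus and should give the linear skipped enyne, and the weak carbonate base should not isomerise the doubly activated CH2.

Step 5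
Reactants: 2 2,6-dihydroxy-4-methoxybenzaldehyde; 7 2,4-bis(methoxymethoxy)-1-(5-methylhex-4-en-1-yn-1-yl)benzene
Product: 8 2-[2,4-bis(methoxymethoxy)phenyl]-5-hydroxy-7-methoxy-3-(3-methylbut-2-en-1-yl)-4H-chromen-4-one
Conditions: [RhCl(cod)]2 (2 mol %), C5H2Ph4 (8 mol %), Cu(OAc)2·H2O (2.2 equiv), o-xylene, 130 °C, N2
Reagents that add atoms: none
Why: Rhodium-catalysed oxidative [4+2] annulation of a salicylaldehyde with an internal alkyne through formyl C–H activation, a known chromone synthesis that accepts 1-aryl-1-alkynes. A rhodium(III) phenoxide formed at either of the two equivalent hydroxyls of 2 cleaves the adjacent formyl C–H bond to give a five-membered aryloxy(acyl)rhodium ring; the alkyne of 7 inserts into the Rh–acyl bond (new C3–C4 bond) to give a seven-membered ring in which rhodium holds the aryl-bearing carbon; C–O reductive elimination forms O1–C2, and Cu(OAc)2 returns Rh(I) to Rh(III). The pyranone is thus closed by reductive elimination from the seven-membered metallacycle and not by a Baldwin-type attack, both ring bonds being made in one catalytic cycle. No stereocentre is formed. The selectivity that matters is the orientation of insertion: the acyl group should migrate to the alkyl-substituted alkyne carbon while rhodium stays on the aryl-substituted carbon, the orientation usual for 1-aryl-1-alkynes in this reaction class, and the 2-OMOM oxygen of 7 can reinforce it by five-membered chelation to rhodium; this places the aryl group on C2 and the prenyl CH2 on C3. Chemoselectivity rests on the alkyne being a far better ligand and insertion partner than the remote trisubstituted prenyl alkene, on the MOM acetals tolerating acetate and acetic acid, and on the spectator hydroxyl staying hydrogen-bonded to the carbonyl oxygen, where it becomes the chelated 5-OH of 8.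

Step 6
Reactants: 8 2-[2,4-bis(methoxymethoxy)phenyl]-5-hydroxy-7-methoxy-3-(3-methylbut-2-en-1-yl)-4H-chromen-4-one
Product: 9 2-(2,4-dihydroxyphenyl)-5-hydroxy-7-methoxy-3-(3-methylbut-2-en-1-yl)-4H-chromen-4-one
Conditions: 3 M aq HCl, MeOH, 40 °C
Reagents that add atoms: none
Why: Acid-catalysed transacetalisation of the two aryl MOM ethers to methanol; the acetal oxygens are protonated far more readily than the trisubstituted alkene, ring closure of the 2′-OH onto the prenyl group would have to form an eight-membered ring, and the 7-OMe ether is inert under these conditions.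

## Compound list

1 | 2,4,6-trihydroxybenzaldehyde | O=Cc1c(O)cc(O)cc1O | starting material
2 | 2,6-dihydroxy-4-methoxybenzaldehyde | COc1cc(O)c(C=O)c(O)c1 | intermediate
3 | 2,4-dihydroxybenzaldehyde | O=Cc1ccc(O)cc1O | starting material
4 | 2,4-bis(methoxymethoxy)benzaldehyde | COCOc1ccc(C=O)c(OCOC)c1 | intermediate
5 | 1-ethynyl-2,4-bis(methoxymethoxy)benzene | C#Cc1ccc(OCOC)cc1OCOC | intermediate
6 | 1-bromo-3-methylbut-2-ene (prenyl bromide) | CC(C)=CCBr | starting material
7 | 2,4-bis(methoxymethoxy)-1-(5-methylhex-4-en-1-yn-1-yl)benzene | CC(C)=CCC#Cc1ccc(OCOC)cc1OCOC | intermediate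
8 | 2-[2,4-bis(methoxymethoxy)phenyl]-5-hydroxy-7-methoxy-3-(3-methylbut-2-en-1-yl)-4H-chromen-4-one | COCOc1ccc(-c2oc3cc(OC)cc(O)c3c(=O)c2CC=C(C)C)c(OCOC)c1 | intermediate
9 | 2-(2,4-dihydroxyphenyl)-5-hydroxy-7-methoxy-3-(3-methylbut-2-en-1-yl)-4H-chromen-4-one | COc1cc(O)c2c(=O)c(CC=C(C)C)c(-c3ccc(O)cc3O)oc2c1 | target

## Step count and risk

Total step count: 6. Longest linear sequence: 5 steps (3 → 4 → 5 → 7 → 8 → 9; steps 2, 3, 4, 5, 6).

**Step 5 (key step).** What may go wrong:
- insertion of the alkyne in the reverse orientation (aryl ending on C3);
- isomerisation of the skipped enyne to a conjugated allene or enyne in hot acetate before insertion;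
- decarbonylation of the acyl-rhodium species;
- loss of the 2-OMOM group followed by attack of the freed phenol on the alkyne;
- slow turnover because the 5-hydroxy-4-oxo chelate of the product binds copper and rhodium.

Fallback by known chemistry, setting out from 4 and returning at 9: Pinnick oxidation of 4 (NaClO2, NaH2PO4, 2-methylbut-2-ene) would give 2,4-bis(methoxymethoxy)benzoic acid F1. Purchased 1-(2,6-dihydroxy-4-methoxyphenyl)ethanone F2 would be converted with MOMCl and i-Pr2NEt into 1-[2-hydroxy-4-methoxy-6-(methoxymethoxy)phenyl]ethanone F3, the second hydroxyl staying chelated. Esterification of F3 with F1 (EDC, DMAP) would give 2-acetyl-5-methoxy-3-(methoxymethoxy)phenyl 2,4-bis(methoxymethoxy)benzoate F4. Baker–Venkataraman acyl transfer (LiHMDS, THF) would give 1-[2,4-bis(methoxymethoxy)phenyl]-3-[2-hydroxy-4-methoxy-6-(methoxymethoxy)phenyl]propane-1,3-dione F5. C-alkylation with 6 (K2CO3, acetone) would give 1-[2,4-bis(methoxymethoxy)phenyl]-3-[2-hydroxy-4-methoxy-6-(methoxymethoxy)phenyl]-2-(3-methylbut-2-en-1-yl)propane-1,3-dione F6, which is the compound A1 of Alternative 1. Methanolic HCl should then close the pyranone and remove the three MOM groups in one operation to give 9.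

**Step 4.** What may go wrong: attack at the tertiary terminus of the prenyl unit (SN2′) giving the branched 1,1-dimethylallyl alkyne, oxidative homocoupling of the alkyne by adventitious oxygen, and base-induced migration of the doubly activated CH2. Fallback, which forms the aryl–alkyne bond instead and settles the regiochemistry on a cheap distillable compound, setting out from 6 and returning at 7: 6 with ethynylmagnesium bromide and catalytic CuCl in THF would give 5-methylhex-4-en-1-yne F7, separated from its branched isomer by distillation. Purchased 4-iodobenzene-1,3-diol F8 would be protected (MOMCl, i-Pr2NEt) as 1-iodo-2,4-bis(methoxymethoxy)benzene F9. Sonogashira coupling of F9 with F7 (Pd(PPh3)2Cl2, CuI, Et3N) should give 7.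

**Step 1.** What may go wrong: over-methylation at a second oxygen and C-methylation of the phloroglucinol nucleus, both lowering the amount of mono-ether. Fallback, which moves the methylation to the stage where the chelated 5-OH and the free 7-OH differ most, setting out from 1 and returning at 8: annulation of 1 with 7 under the conditions of step 5 would give 2-[2,4-bis(methoxymethoxy)phenyl]-5,7-dihydroxy-3-(3-methylbut-2-en-1-yl)-4H-chromen-4-one F10. Methylation of F10 with MeI and K2CO3 in acetone should occur only at the non-chelated 7-OH and give 8.

**Step 6.** What may go wrong: acid-promoted addition of methanol, water or HCl to the prenyl double bond, or hydroalkoxylation by the freed 2′-OH, during removal of the acetals. Fallback, which replaces the acid-labile groups by fluoride-labile ones, setting out from 3 and returning at 9: 3 with SEMCl and i-Pr2NEt would give 2,4-bis{[2-(trimethylsilyl)ethoxy]methoxy}benzaldehyde F11. Ohira–Bestmann homologation would give 1-ethynyl-2,4-bis{[2-(trimethylsilyl)ethoxy]methoxy}benzene F12. Copper-catalysed coupling with 6 would give 1-(5-methylhex-4-en-1-yn-1-yl)-2,4-bis{[2-(trimethylsilyl)ethoxy]methoxy}benzene F13. Annulation with 2 as in step 5 would give 5-hydroxy-7-methoxy-3-(3-methylbut-2-en-1-yl)-2-(2,4-bis{[2-(trimethylsilyl)ethoxy]methoxy}phenyl)-4H-chromen-4-one F14. TBAF in THF/DMPU at 60 °C should then release 9 without any acid.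

## Further compounds

F1 | step 5 | 2,4-bis(methoxymethoxy)benzoic acid | COCOc1ccc(C(=O)O)c(OCOC)c1
F2 | step 5 | 1-(2,6-dihydroxy-4-methoxyphenyl)ethanone (purchased) | CC(=O)c1c(O)cc(OC)cc1O
F3 | step 5 | 1-[2-hydroxy-4-methoxy-6-(methoxymethoxy)phenyl]ethanone | COCOc1cc(OC)cc(O)c1C(C)=O
F4 | step 5 | 2-acetyl-5-methoxy-3-(methoxymethoxy)phenyl 2,4-bis(methoxymethoxy)benzoate | COCOc1ccc(C(=O)Oc2cc(OC)cc(OCOC)c2C(C)=O)c(OCOC)c1
F5 | step 5 | 1-[2,4-bis(methoxymethoxy)phenyl]-3-[2-hydroxy-4-methoxy-6-(methoxymethoxy)phenyl]propane-1,3-dione | COCOc1ccc(C(=O)CC(=O)c2c(O)cc(OC)cc2OCOC)c(OCOC)c1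
F6 | step 5 | 1-[2,4-bis(methoxymethoxy)phenyl]-3-[2-hydroxy-4-methoxy-6-(methoxymethoxy)phenyl]-2-(3-methylbut-2-en-1-yl)propane-1,3-dione | COCOc1ccc(C(=O)C(CC=C(C)C)C(=O)c2c(O)cc(OC)cc2OCOC)c(OCOC)c1
F7 | step 4 | 5-methylhex-4-en-1-yne | C#CCC=C(C)C
F8 | step 4 | 4-iodobenzene-1,3-diol (purchased) | Oc1ccc(I)c(O)c1
F9 | step 4 | 1-iodo-2,4-bis(methoxymethoxy)benzene | COCOc1ccc(I)c(OCOC)c1
F10 | step 1 | 2-[2,4-bis(methoxymethoxy)phenyl]-5,7-dihydroxy-3-(3-methylbut-2-en-1-yl)-4H-chromen-4-one | COCOc1ccc(-c2oc3cc(O)cc(O)c3c(=O)c2CC=C(C)C)c(OCOC)c1
F11 | step 6 | 2,4-bis{[2-(trimethylsilyl)ethoxy]methoxy}benzaldehyde | C[Si](C)(C)CCOCOc1ccc(C=O)c(OCOCC[Si](C)(C)C)c1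
F12 | step 6 | 1-ethynyl-2,4-bis{[2-(trimethylsilyl)ethoxy]methoxy}benzene | C#Cc1ccc(OCOCC[Si](C)(C)C)cc1OCOCC[Si](C)(C)C
F13 | step 6 | 1-(5-methylhex-4-en-1-yn-1-yl)-2,4-bis{[2-(trimethylsilyl)ethoxy]methoxy}benzene | CC(C)=CCC#Cc1ccc(OCOCC[Si](C)(C)C)cc1OCOCC[Si](C)(C)C
F14 | step 6 | 5-hydroxy-7-methoxy-3-(3-methylbut-2-en-1-yl)-2-(2,4-bis{[2-(trimethylsilyl)ethoxy]methoxy}phenyl)-4H-chromen-4-one | COc1cc(O)c2c(=O)c(CC=C(C)C)c(-c3ccc(OCOCC[Si](C)(C)C)cc3OCOCC[Si](C)(C)C)oc2c1
A1 | alternative 1 | 1-[2,4-bis(methoxymethoxy)phenyl]-3-[2-hydroxy-4-methoxy-6-(methoxymethoxy)phenyl]-2-(3-methylbut-2-en-1-yl)propane-1,3-dione | COCOc1ccc(C(=O)C(CC=C(C)C)C(=O)c2c(O)cc(OC)cc2OCOC)c(OCOC)c1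
A2 | alternative 2 | 2-[2,4-bis(methoxymethoxy)phenyl]-3-iodo-7-methoxy-5-(methoxymethoxy)-4H-chromen-4-one | COCOc1ccc(-c2oc3cc(OC)cc(OCOC)c3c(=O)c2I)c(OCOC)c1
A3 | alternative 3 | 5-hydroxy-7-methoxy-2-{4-(methoxymethoxy)-2-[(3-methylbut-2-en-1-yl)oxy]phenyl}-4H-chromen-4-one | COCOc1ccc(-c2cc(=O)c3c(O)cc(OC)cc3o2)c(OCC=C(C)C)c1
A4 | alternative 3 | 5-hydroxy-2-[2-hydroxy-4-(methoxymethoxy)-3-(2-methylbut-3-en-2-yl)phenyl]-7-methoxy-4H-chromen-4-one | COCOc1ccc(-c2cc(=O)c3c(O)cc(OC)cc3o2)c(O)c1C(C)(C)C=C
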